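(The numbers in the tables stem from a simulated flask with constants of no real substance; the scatter is artificial.)

Start with the rate.

| flask | electrophile | nucleophile | remark | time |
|---|---|---|---|---|
| eta | 10 mM | 15 mM | run made earlier |  |
| zeta | 10 mM | 53 mM | run made earlier |  |
| Sunday's | 10 mM | 10.0 mM |  | 20 h |
| Monday's | 10 mM | 21.0 mM |  | 20 h |
| Wednesday's | 10 mM | 42.0 mM |  | 20 h |

| run | time / h | electrophile / % | product / % |
|---|---|---|---|
| eta | 2.50 | 79.0 | 21.0 |
| eta | 5.00 | 73.5 | 28.6 |
| eta | 8.00 | 67.1 | 33.2 |
| eta | 10.0 | 63.8 | 35.7 |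
| eta | 12.0 | 59.9 | 38.9 |
| eta | 15.0 | 59.5 | 42.1 |
| zeta | 2.50 | 56.7 | 44.4 |
| zeta | 5.00 | 43.5 | 57.1 |
| zeta | 8.00 | 34.4 | 64.8 |
| zeta | 10.0 | 29.0 | 68.3 |
| zeta | 12.0 | 27.1 | 72.1 |
| zeta | 15.0 | 25.4 | 77.7 |

(each reading ± 1 percentage point)

- part of the electrophile that has reacted at the end, Sunday's
- part of the electrophile that has reacted at the end, Monday's
- part of the electrophile that has reacted at the end, Wednesday's
- what raising the concentration of nucleophile from its lowest to its highest value here does to the part of the electrophile that has reacted (changes below 5 percentage points count as none) (no change / it falls / it rises)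

- a reading or a percentage of product counts all its forms, free or not

I follow r, the rate of loss of electrophile divided by the electrophile present, a pseudo-first-order constant of the moment. Over the opening 2.50 h the eta run reads r = 0.0943 h⁻¹ and the zeta run 0.227 h⁻¹. Between 10.0 h and 15.0 h they read 0.0140 h⁻¹ and 0.0265 h⁻¹. So r falls by a factor of 6.74 in eta and 8.57 in zeta, as readings. Nucleophile spent on product, one per product, gives factors of 1.39 and 1.17, less than the slowing, so further factors of 4.85 and 7.32 remain unaccounted for.

Summed over time, r gives the exposure X = −ln(fraction of electrophile left). In eta, between 5.00 h and 15.0 h, X grows as t^m with m = 0.476. At 15.0 h, zeta against eta gives X growing as c^n, with c the nucleophile charged and n = 0.769. Eta carried to 20 h has the end exposure X* = 0.595. A flask with this electrophile and time then gets X*(c/15 mM)^n, and one minus exp(−X) reacts. That gives X = 0.436, 0.771 and 1.31, so I commit to 35.3%, 53.7% and 73.0% reacted on Sunday's, Monday's and Wednesday's.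

The forecast gives 35%, 53% and 72% on Sunday's, Monday's and Wednesday's, and for raising the nucleophile it rises, reading “a time-dependent slowdown, such as a decaying active species”.

The flasks give 34.1%, 55.7% and 75.6%, so from lowest to highest nucleophile it rises, by 41 percentage points.

    electrophile + nucleophile → acid set free + product (k = 13.0 M⁻¹ h⁻¹)
    nucleophile + acid set free ⇌ protonated nucleophile, settled at all times (K = 7.40 × 10⁵ M⁻¹)
    crystals ⇌ product, rate k3*(cs3 - [product]) while solid is left; crystals form when [product] > cs3 (solubility = 4.00 mM, k = 4.30 h⁻¹)
    2 nucleophile → homo dimer (k = 9.80 M⁻¹ h⁻¹)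
    nucleophile ⇌ dormant form (K = 1.30, k = 0.590 h⁻¹)

Sunday's reaches X = 0.417 against my 0.436. It has not come to rest, but at ten times the time its X grows by a factor of 1.35 and Wednesday's by 1.94, both less than the 2.99 of t^m. At that time the part reacted stands at 42.9% on Sunday's, 70.9% on Monday's and 93.5% on Wednesday's. Free nucleophile in Sunday's falls from 5.6% of its charge at 20.0 h to 0.119% at 200 h. At 20.0 h in Sunday's, electrophile's half-life by its reaction with nucleophile is 95 h, longer than the run.

For the neighbour of Sunday's charged with 25 mM of nucleophile, X* gives X = 0.882, so 58.6% reacted. That flask gives 61.0%.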